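**Plan**

- Retrosynthesis: C6–OH is traced back through NH2 to NO2. The pyranone ring is then cut at C2–C3 and at O1–C8a, giving the enol silane of 1-(4-bromo-2-fluoro-5-nitrophenyl)ethanone and silyl-protected 6-hydroxy-6-methylheptan-2-one.
- Enabling feature: C2 is a fully substituted ether carbon β to the C4 ketone (aldol relationship C4–C3–C2–O1). O1 sits on C8a of the benzene ring, ortho to the C4 acyl carbon and para to C6, so a fluorine at C8a flanked by acyl (ortho) and nitro (para) can be displaced by the aldol oxygen.
- Forward: nitration fixes the substitution pattern of the purchased benzene ring; sulcatone is hydrated and silylated; the fragments are joined at C2–C3 and the pyranone ring, the only ring made, closes at O1–C8a in the same flask.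
- Stereochemistry: the single stereocentre C2 comes from catalyst-controlled addition of the enol silane to the re face of the methyl ketone inside a confined chiral counter-anion; the C2–O1 bond is never broken afterwards.
- End game: the nitro helper (regiochemical marker, SNAr activator, latent hydroxyl) is reduced and exchanged for OH by way of the diazonium ion.

Key step: step 5

Remark: which antipode of the IDPi acid sends this class of nucleophile to the re face of the ketone is to be established in a trial run. IDPi here means the imidodiphosphorimidate acid HN[P(=NSO2CF3)(O,O'-diolate)]2, in which each diolate is the same enantiomer of 3,3'-bis[3,5-bis(trifluoromethyl)phenyl]-1,1'-binaphthalene-2,2'-diolate.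

Step 1
Reactants: 1 1-(4-bromo-2-fluorophenyl)ethan-1-one
Product: 2 1-(4-bromo-2-fluoro-5-nitrophenyl)ethan-1-one
Conditions: fuming HNO3, conc. H2SO4, −10 → 0 °C
Reagents that add atoms: nitric acid, O[N+](=O)[O-]
Why: Electrophilic aromatic nitration should go to C5 because that position is para to fluorine, ortho to bromine and meta to the acetyl group, whereas C3 is flanked by both halogens and C6 is ortho to the acyl group.

Step 2
Reactants: 2 1-(4-bromo-2-fluoro-5-nitrophenyl)ethan-1-one
Product: 3 {[1-(4-bromo-2-fluoro-5-nitrophenyl)ethenyl]oxy}trimethylsilane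
Conditions: Me3SiOTf, i-Pr2NEt, CH2Cl2, 0 °C; non-aqueous work-up, used crude
Reagents that add atoms: trimethylsilyl trifluoromethanesulfonate, C[Si](C)(C)OS(=O)(=O)C(F)(F)F
Why: Soft enolisation with O-silylation of an aryl methyl ketone (silyl triflate and a hindered tertiary amine) should give the terminal silyl enol ether, the non-nucleophilic base sparing the activated C–F bond.

Step 3
Reactants: 4 6-methylhept-5-en-2-one (sulcatone)
Product: 5 6-hydroxy-6-methylheptan-2-one
Conditions: 35% aq. H2SO4, 0 → 20 °C; neutralise
Reagents that add atoms: water, O
Why: Acid-catalysed Markovnikov hydration of the trisubstituted alkene should proceed through the tertiary cation and leave the ketone untouched.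

Step 4
Reactants: 5 6-hydroxy-6-methylheptan-2-one
Product: 6 6-methyl-6-[(trimethylsilyl)oxy]heptan-2-one
Conditions: Me3SiCl, imidazole, CH2Cl2, 0 → 20 °C
Reagents that add atoms: chlorotrimethylsilane, C[Si](C)(C)Cl
Why: Standard silylation of a tertiary alcohol (chlorosilane with imidazole) masks the hydroxyl so that it neither protonates the enol silane nor consumes silylium in the next step.

Step 5
Reactants: 3 {[1-(4-bromo-2-fluoro-5-nitrophenyl)ethenyl]oxy}trimethylsilane, 6 6-methyl-6-[(trimethylsilyl)oxy]heptan-2-one
Product: 9 (S)-7-bromo-2-(4-hydroxy-4-methylpentyl)-2-methyl-6-nitrochroman-4-one, via open-chain bis(trimethylsilyl) aldol ether 7 (not isolated), via ring-closed trimethylsilyl ether 8 (not isolated)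
Conditions: IDPi (1 mol %, the antipode that gives (S)-7), 6 in excess, toluene, −78 → −40 °C; then Bu4N[Ph3SiF2] (10 mol %), THF, −78 → −20 °C; then 1 M aq. HCl, 0 °C
Reagents that add atoms: none
Why: Proposed new method: the chiral acid is silylated by 3, the silylium–IDPi ion pair O-silylates ketone 6, and inside the confined anion, which tells the methyl group from the long chain, enol silane 3 should attack the re face so that C3–C2 forms as the (S) centre of 7 while silyl transfer closes the cycle. The closest known reaction type is the IDPi/silylium-catalysed Mukaiyama aldol addition of silyl ketene acetals to simple ketones, in which methyl is distinguished even from ethyl; the step beyond precedent is the ketone-derived, electron-poor enol silane, which is less nucleophilic but should still suffice for a silylated ketone. Catalytic fluoride then attacks silicon of the aldol silyl ether and the alkoxide adds to C8a, which carries fluorine and is ortho to the C4 acyl group and para to the nitro group; loss of fluoride from the Meisenheimer intermediate closes the pyranone ring at O1–C8a (6-exo-trig addition–elimination with respect to C8a=C8) and the expelled fluoride unmasks the next molecule, as in the known fluoride-catalysed SNAr etherification of silyl ethers with activated aryl fluorides. The new stereocentre C2 is controlled only by the catalyst in the C–C bond formation and is untouched by the ring closure because the C2–O1 bond is never broken. The step needs enantioface selectivity (confined counter-anion), cross- over self-addition (aliphatic ketone 6 in excess is the better silyl acceptor and electrophile), C8a over C7 (fluoride is the better nucleofuge and only C8a gives a six-membered ring) and ring closure faster than retro-aldol cleavage, which the para-nitro group and the merely catalytic amount of base are meant to secure. Dilute acid finally removes the side-chain silyl group.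

Step 6
Reactants: 9 (S)-7-bromo-2-(4-hydroxy-4-methylpentyl)-2-methyl-6-nitrochroman-4-one
Product: 10 (S)-6-amino-7-bromo-2-(4-hydroxy-4-methylpentyl)-2-methylchroman-4-one
Conditions: H2 (1 atm), 5% Pt/C (sulfided), EtOAc, 20 °C
Reagents that add atoms: none
Why: Chemoselective catalytic hydrogenation of a nitroarene over sulfided platinum should reduce NO2 to NH2 under neutral conditions at room temperature, leaving the aryl bromide, the ketone and the nitro-activated aryl ether at C2 intact.

Step 7
Reactants: 10 (S)-6-amino-7-bromo-2-(4-hydroxy-4-methylpentyl)-2-methylchroman-4-one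
Product: 12 (S)-7-bromo-6-hydroxy-2-(4-hydroxy-4-methylpentyl)-2-methylchroman-4-one, via arenediazonium hydrogensulfate 11 (not isolated)
Conditions: NaNO2, 2 M aq. H2SO4–MeCN, 0 °C; then aq. Cu(NO3)2·3H2O (large excess), Cu2O (cat.), 20 °C
Reagents that add atoms: water, O
Why: Diazotisation followed by copper-mediated hydroxy-dediazoniation (Sandmeyer-type radical hydroxylation) should replace the diazonium group at C6 by OH at room temperature in dilute acid, conditions the tertiary alcohol, the bromide and the C2 stereocentre should survive.

**Compound list**

1 | 1-(4-bromo-2-fluorophenyl)ethan-1-one | CC(=O)c1ccc(Br)cc1F | starting material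
2 | 1-(4-bromo-2-fluoro-5-nitrophenyl)ethan-1-one | CC(=O)c1cc([N+](=O)[O-])c(Br)cc1F | intermediate
3 | {[1-(4-bromo-2-fluoro-5-nitrophenyl)ethenyl]oxy}trimethylsilane | C=C(O[Si](C)(C)C)c1cc([N+](=O)[O-])c(Br)cc1F | intermediate
4 | 6-methylhept-5-en-2-one (sulcatone) | CC(=O)CCC=C(C)C | starting material
5 | 6-hydroxy-6-methylheptan-2-one | CC(=O)CCCC(C)(C)O | intermediate
6 | 6-methyl-6-[(trimethylsilyl)oxy]heptan-2-one | CC(=O)CCCC(C)(C)O[Si](C)(C)C | intermediate
7 | (S)-1-(4-bromo-2-fluoro-5-nitrophenyl)-3,7-dimethyl-3,7-bis[(trimethylsilyl)oxy]octan-1-one | CC(C)(O[Si](C)(C)C)CCC[C@@](O[Si](C)(C)C)(C)CC(=O)c1cc([N+](=O)[O-])c(Br)cc1F | intermediate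
8 | (S)-7-bromo-2-methyl-2-{4-methyl-4-[(trimethylsilyl)oxy]pentyl}-6-nitrochroman-4-one | CC(C)(O[Si](C)(C)C)CCC[C@@]1(C)CC(=O)c2cc([N+](=O)[O-])c(Br)cc2O1 | intermediate
9 | (S)-7-bromo-2-(4-hydroxy-4-methylpentyl)-2-methyl-6-nitrochroman-4-one | CC(C)(O)CCC[C@@]1(C)CC(=O)c2cc([N+](=O)[O-])c(Br)cc2O1 | intermediate
10 | (S)-6-amino-7-bromo-2-(4-hydroxy-4-methylpentyl)-2-methylchroman-4-one | CC(C)(O)CCC[C@@]1(C)CC(=O)c2cc(N)c(Br)cc2O1 | intermediate
11 | (S)-7-bromo-2-(4-hydroxy-4-methylpentyl)-2-methyl-4-oxochroman-6-diazonium hydrogensulfate | CC(C)(O)CCC[C@@]1(C)CC(=O)c2cc([N+]#N)c(Br)cc2O1.OS(=O)(=O)[O-] | intermediate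
12 | (S)-7-bromo-6-hydroxy-2-(4-hydroxy-4-methylpentyl)-2-methylchroman-4-one | CC(C)(O)CCC[C@@]1(C)CC(=O)c2cc(O)c(Br)cc2O1 | target

**Step count**

Total steps: 7. Longest linear sequence: 5 steps (steps 1, 2, 5, 6, 7; the branch through steps 3, 4, 5, 6, 7 is equally long).

**Steps most likely to fail**

Step 5 (proposed new method). What may go wrong: slow C–C bond formation with the electron-poor enol silane, insufficient facial discrimination by the catalyst, or erosion of enantiomeric purity by retro-aldol cleavage before ring closure or by reversible opening of the nitro-activated aryl ether. The fallback uses known chemistry, sets out from 3 and 6 and comes back at 9. The two fragments are joined without stereocontrol by an achiral silyl triflimide-catalysed Mukaiyama aldol addition (Me3SiNTf2, CH2Cl2, −78 °C), which should give the racemic open-chain bis(trimethylsilyl) aldol ether F1. Catalytic Bu4N[Ph3SiF2] in THF should close it to the racemic ring-closed silyl ether F2, and dilute aqueous HCl should give the racemic nitrochromanone F3. Preparative supercritical-fluid chromatography on a chiral stationary phase then separates 9 from the (R)-enantiomer F4, and 9 goes on into step 6.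

Step 7. What may go wrong: reduction of the diazonium ion to the arene, azo coupling with amine not yet diazotised, or ionisation of the tertiary alcohol in the acidic medium. The fallback sets out from 10 and comes back at 12. Deaminative borylation with t-BuONO and B2pin2 in MeCN at 20 °C should give the aryl pinacol boronate (S)-7-bromo-2-(4-hydroxy-4-methylpentyl)-2-methyl-6-(4,4,5,5-tetramethyl-1,3,2-dioxaborolan-2-yl)chroman-4-one F5. Oxidation of the C–B bond with NaBO3·4H2O in THF–H2O at 20 °C then gives 12, so the C6–O bond is made by boron oxidation and not by trapping of the diazonium ion with water.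

Step 2. What may go wrong: attack of the base on the doubly activated C–F bond during enolisation, or hydrolysis of the enol silane during isolation. The fallback sets out from 2 and comes back at 3. α-Bromination of the acetyl group (Br2, AcOH, 20 °C) should give 2-bromo-1-(4-bromo-2-fluoro-5-nitrophenyl)ethan-1-one F6. Reductive silylation of this α-bromo ketone (Zn dust, Me3SiCl, MeCN, 0 °C) then generates 3 through the zinc enolate without any amine base; zinc is kept to one equivalent at low temperature so that insertion into the C–Br bond next to the ketone outruns electron transfer to the nitroarene.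

Further compounds
F1 | step 5 | racemic 1-(4-bromo-2-fluoro-5-nitrophenyl)-3,7-dimethyl-3,7-bis[(trimethylsilyl)oxy]octan-1-one | CC(C)(O[Si](C)(C)C)CCCC(C)(O[Si](C)(C)C)CC(=O)c1cc([N+](=O)[O-])c(Br)cc1F
F2 | step 5 | racemic 7-bromo-2-methyl-2-{4-methyl-4-[(trimethylsilyl)oxy]pentyl}-6-nitrochroman-4-one | CC(C)(O[Si](C)(C)C)CCCC1(C)CC(=O)c2cc([N+](=O)[O-])c(Br)cc2O1
F3 | step 5 | racemic 7-bromo-2-(4-hydroxy-4-methylpentyl)-2-methyl-6-nitrochroman-4-one | CC(C)(O)CCCC1(C)CC(=O)c2cc([N+](=O)[O-])c(Br)cc2O1
F4 | step 5 | (R)-7-bromo-2-(4-hydroxy-4-methylpentyl)-2-methyl-6-nitrochroman-4-one | CC(C)(O)CCC[C@]1(C)CC(=O)c2cc([N+](=O)[O-])c(Br)cc2O1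
F5 | step 7 | (S)-7-bromo-2-(4-hydroxy-4-methylpentyl)-2-methyl-6-(4,4,5,5-tetramethyl-1,3,2-dioxaborolan-2-yl)chroman-4-one | CC(C)(O)CCC[C@@]1(C)CC(=O)c2cc(B3OC(C)(C)C(C)(C)O3)c(Br)cc2O1
F6 | step 2 | 2-bromo-1-(4-bromo-2-fluoro-5-nitrophenyl)ethan-1-one | O=C(CBr)c1cc([N+](=O)[O-])c(Br)cc1F
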